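**Strategy.** Everything rests on one disconnection: the bond from the spiro carbon C3, which is shared by the cyclohexane-1,3,5-trione ring (C1–C2–C3–C4–C5–C9) and the cyclopentane, to the ring methylene C8'. C3 is para to O–C9 in the phloroglucinol that the trione ring hides, so the bond is forged by base-induced para-alkylative dearomatization of phenol 12, a benzoyl-substituted benzoxepine whose benzylic stereocentre C5' carries a CMe2CH2CH2Cl arm. One operation turns the flat arene into the dienone, creates quaternary C3 and closes the cyclopentane, while the temporary oxepine ring dictates the C3/C5' relationship and later feeds a Claisen–Cope relay and a cationic closure that complete the cage.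

Key step: step 10

Atom labels used below: trione ring C1(benzoyl)–C2(=O)–C3(spiro)–C4(=O)–C5(geranyl)–C9(=O); bridge C5–C6H2–C7H–C8Me2–C1; bridge C7–C4'H2–C5'H–C3; cyclopentane C3–C8'H2–C7'H2–C6'Me2–C5'. O2, O4 and O9 are the oxygens on C2, C4 and C9.

Assumption: the facial sense of the CuH/SEGPHOS reduction (step 6) is ligand-controlled; whichever ligand antipode gives (4R)-9 is used. Compounds 1, 5 and 17 are taken as commercial.

Step 1
Reactants: 1 3,3-dimethyloxolan-2-one
Product: 2 4-chloro-2,2-dimethylbutanoyl chloride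
Conditions: SOCl2 (1.5 equiv), ZnCl2 (5 mol %), neat, 60 °C
Reagents that add atoms: thionyl chloride O=S(Cl)Cl
Why: ZnCl2-catalysed ring-opening chlorination of a γ-lactone with thionyl chloride (chloride attack at the primary O–CH2 of the acyl-activated lactone) is the standard entry to 4-chlorobutanoyl chlorides and creates no stereocentre.

Step 2
Reactants: 2 4-chloro-2,2-dimethylbutanoyl chloride
Product: 4 ethyl 6-chloro-4,4-dimethyl-3-oxohexanoate, via acylmalonic half-ester 3 (not isolated)
Conditions: KO2CCH2CO2Et, MgCl2, Et3N, MeCN, 0 °C → rt; then 2 M HCl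
Reagents that add atoms: potassium ethyl malonate CCOC(=O)CC(=O)[O-].[K+]
Why: Magnesium-mediated C-acylation of the malonate half-ester followed by decarboxylation on acidification (Rathke/Clay β-keto ester synthesis) tolerates the hindered, non-enolisable acid chloride and the primary chloride.

Step 3
Reactants: 4 ethyl 6-chloro-4,4-dimethyl-3-oxohexanoate; 5 phloroglucinol
Product: 6 4-(4-chloro-2-methylbutan-2-yl)-5,7-dihydroxy-2H-chromen-2-one
Conditions: MeSO3H, 25 → 45 °C
Reagents that add atoms: none
Why: Pechmann condensation (acid-promoted hydroxyalkylation of the electron-rich arene by the ketone, then lactonisation) can give only one coumarin because phloroglucinol is threefold symmetric.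

Step 4
Reactants: 6 4-(4-chloro-2-methylbutan-2-yl)-5,7-dihydroxy-2H-chromen-2-one
Product: 7 8-benzoyl-4-(4-chloro-2-methylbutan-2-yl)-5,7-dihydroxy-2H-chromen-2-one
Conditions: BzCl (1.2 equiv), AlCl3 (3 equiv), PhNO2, 70 °C
Reagents that add atoms: benzoyl chloride O=C(Cl)c1ccccc1
Why: Friedel–Crafts benzoylation of 5,7-dihydroxy-4-alkylcoumarins is known to favour C8 (between the ring oxygen and 7-OH), which places the benzoyl group next to the lactone oxygen that later becomes O2.

Step 5
Reactants: 7 8-benzoyl-4-(4-chloro-2-methylbutan-2-yl)-5,7-dihydroxy-2H-chromen-2-one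
Product: 8 8-benzoyl-4-(4-chloro-2-methylbutan-2-yl)-7-hydroxy-5-methoxy-2H-chromen-2-one
Conditions: MeI (1.05 equiv), K2CO3 (1.1 equiv), acetone, rt
Reagents that add atoms: iodomethane CI
Why: Williamson etherification should take the free 5-OH because the 7-OH is deactivated by its hydrogen bond to the new ketone, so the methyl ether masks the one phenol (O4) that could later compete with O2.

Step 6
Reactants: 8 8-benzoyl-4-(4-chloro-2-methylbutan-2-yl)-7-hydroxy-5-methoxy-2H-chromen-2-one
Product: 9 (4R)-8-benzoyl-4-(4-chloro-2-methylbutan-2-yl)-7-hydroxy-5-methoxy-3,4-dihydro-2H-chromen-2-one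
Conditions: Cu(OAc)2 (5 mol %), (R)-DTBM-SEGPHOS (5.5 mol %), (EtO)2MeSiH, t-BuOH, THF/PhMe, 0 °C → rt; NH4F, MeOH work-up
Reagents that add atoms: none
Why: Copper hydride-catalysed asymmetric conjugate reduction of a β,β-disubstituted unsaturated lactone (CuH–SEGPHOS type) delivers hydride to one face of C4 and sets the only externally controlled stereocentre (C5', R), the bis-ortho-substituted chelated diaryl ketone and the alkyl chloride being expected to stay inert.

Step 7
Reactants: 9 (4R)-8-benzoyl-4-(4-chloro-2-methylbutan-2-yl)-7-hydroxy-5-methoxy-3,4-dihydro-2H-chromen-2-one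
Product: 10 dimethylsulfoxonium (4R)-4-(3-benzoyl-2,4-dihydroxy-6-methoxyphenyl)-7-chloro-5,5-dimethyl-2-oxoheptylide
Conditions: Me3S(O)I (3.5 equiv), KOt-Bu (3.5 equiv), THF, 0 °C → rt
Reagents that add atoms: trimethylsulfoxonium iodide C[S+](C)(C)=O.[I-]
Why: Acylation of dimethylsulfoxonium methylide by the aryl lactone opens the ring to the stabilised β-keto sulfoxonium ylide and frees O2–H without touching the stereocentre.

Step 8
Reactants: 10 dimethylsulfoxonium (4R)-4-(3-benzoyl-2,4-dihydroxy-6-methoxyphenyl)-7-chloro-5,5-dimethyl-2-oxoheptylide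
Product: 11 (5R)-9-benzoyl-5-(4-chloro-2-methylbutan-2-yl)-8-hydroxy-6-methoxy-4,5-dihydro-1-benzoxepin-3(2H)-one
Conditions: [Ir(cod)Cl]2 (2 mol %), DCE (0.01 M), 70 °C
Reagents that add atoms: none
Why: Iridium-catalysed carbenoid formation from the sulfoxonium ylide and intramolecular O–H insertion into the only ortho phenol (O2–H) recloses a seven-membered ring, a one-carbon ring expansion of the lactone that places C6 between O2 and C7.

Step 9
Reactants: 11 (5R)-9-benzoyl-5-(4-chloro-2-methylbutan-2-yl)-8-hydroxy-6-methoxy-4,5-dihydro-1-benzoxepin-3(2H)-one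
Product: 12 (5R)-9-benzoyl-5-(4-chloro-2-methylbutan-2-yl)-8-hydroxy-6-methoxy-3-(propan-2-ylidene)-2,3,4,5-tetrahydro-1-benzoxepine
Conditions: i-PrPPh3I (3 equiv), n-BuLi (3 equiv), THF, 0 °C → rt
Reagents that add atoms: isopropyltriphenylphosphonium iodide CC(C)[P+](c1ccccc1)(c1ccccc1)c1ccccc1.[I-]
Why: Wittig olefination of the ring ketone with the non-stabilised isopropylidene ylide should give the exocyclic tetrasubstituted alkene C7=C8Me2, completing the aryl allyl ether O2–C6–C7=C8, while the hindered chelated benzoyl ketone is not expected to react.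

Step 10
Reactants: 12 (5R)-9-benzoyl-5-(4-chloro-2-methylbutan-2-yl)-8-hydroxy-6-methoxy-3-(propan-2-ylidene)-2,3,4,5-tetrahydro-1-benzoxepine
Product: 13 oxepine-fused spiro[4.5]decadienone (C3 S; C5' R; full description in the compound list)
Conditions: KOt-Bu (1.3 equiv), t-BuOH/THF (1:1), 60 °C
Reagents that add atoms: none
Why: KOt-Bu deprotonates the chelated C9–OH, and the phenoxide, through its para carbon C3, displaces chloride at C8' in an intramolecular SN2 reaction, so that the arene becomes the cross-conjugated 2,5-cyclohexadienone (C9=O flanked by the C1=C2 and C5=C4 enol ethers) with C3 quaternary. The closest known reaction type is Winstein's Ar1-5 participation, the base-mediated para-alkylative dearomatization of 4-(4-halobutyl)phenols to spiro[4.5]decadienones. The cyclopentane C3–C8'–C7'–C6'–C5' closes in the 5-exo-tet mode. The new stereocentre C3 is controlled by C5' through the oxepine tether: the CMe2 arm must stand perpendicular to the arene to reach C3, and with C4' held beside C2 by the seven-membered ring only the face giving the C3-(S)/C5'-(R) spirocycle (C4' syn to C2, the benzoyl side, as in the target) is open. The step needs C- over O-alkylation and ipso over ortho attack: O2 and O4 are capped as ethers, O9 cannot reach C8', attack through C5 would need a seven-membered ring, and the sluggish primary chloride should keep the arm silent through the earlier basic steps.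

Step 11
Reactants: 13 oxepine-fused spiro[4.5]decadienone
Product: 16 Cope product (C5–C6 bridged enol triketone; exocyclic C7=C8Me2), via Claisen ketone 14 (not isolated), via demethylated enol 15 (not isolated)
Conditions: DMSO, 110 °C; then LiCl (6 equiv), 130 °C; 1 M HCl work-up
Reagents that add atoms: none
Why: Thermal Claisen rearrangement of the allyl dienyl ether (O2–C6–C7=C8 onto C1) forms C1–C8 on the C5' face, chloride then demethylates the vinylogous ester (Krapcho-type SN2), and the liberated enolate undergoes a Cope shift through the chair-like C1–C8–C7–C6–C5–C9 array that moves the allyl unit to C5 (new C5–C6 bond) and restores the stabilised benzoyl-triketone enol, the tether fixing the C5 configuration.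

Step 12
Reactants: 16 Cope product; 17 geranyl bromide
Product: 18 C5-geranylated enol triketone (C3 S; C5 S; C5' R)
Conditions: KHMDS (2.2 equiv), THF, −78 °C; then 17 (1.1 equiv), −78 → 0 °C
Reagents that add atoms: none
Why: C-alkylation of the dianion (triketone enolate plus the more basic C5 carbanion) with the allylic bromide should occur at C5, and because C6 is tied into the seven-membered ring the geranyl group can enter only on the open (exo) face.

Step 13
Reactants: 18 C5-geranylated enol triketone
Product: 19 (1R,3S,7R,9R,11S)-11-benzoyl-1-[(2E)-3,7-dimethylocta-2,6-dien-1-yl]-6,6,10,10-tetramethyltetracyclo[7.3.1.1(3,11).0(3,7)]tetradecane-2,12,14-trione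
Conditions: TFA (5 equiv), CH2Cl2, −20 → 0 °C
Reagents that add atoms: none
Why: Biomimetic cationic cyclisation: Markovnikov protonation of the tetrasubstituted alkene at C7 gives the tertiary C8 cation, which the enolic carbon C1 captures in a six-membered ring closure (the type A acylphloroglucinol C1–C8 bond); protonation is reversible, so only the C7 epimer with H exo can close, and C1, C5 and C7 are then fixed by the cage.

**Compound list**

1 | 3,3-dimethyloxolan-2-one (α,α-dimethyl-γ-butyrolactone) | CC1(C)CCOC1=O | starting material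
2 | 4-chloro-2,2-dimethylbutanoyl chloride | CC(C)(CCCl)C(Cl)=O | intermediate
3 | 6-chloro-2-(ethoxycarbonyl)-4,4-dimethyl-3-oxohexanoic acid (magnesium chelate in the flask) | CCOC(=O)C(C(O)=O)C(=O)C(C)(C)CCCl | intermediate
4 | ethyl 6-chloro-4,4-dimethyl-3-oxohexanoate | CCOC(=O)CC(=O)C(C)(C)CCCl | intermediate
5 | phloroglucinol (benzene-1,3,5-triol) | Oc1cc(O)cc(O)c1 | starting material
6 | 4-(4-chloro-2-methylbutan-2-yl)-5,7-dihydroxy-2H-chromen-2-one | O=c1cc(C(C)(C)CCCl)c2c(O)cc(O)cc2o1 | intermediate
7 | 8-benzoyl-4-(4-chloro-2-methylbutan-2-yl)-5,7-dihydroxy-2H-chromen-2-one | O=c1cc(C(C)(C)CCCl)c2c(O)cc(O)c(C(=O)c3ccccc3)c2o1 | intermediate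
8 | 8-benzoyl-4-(4-chloro-2-methylbutan-2-yl)-7-hydroxy-5-methoxy-2H-chromen-2-one | O=c1cc(C(C)(C)CCCl)c2c(OC)cc(O)c(C(=O)c3ccccc3)c2o1 | intermediate
9 | (4R)-8-benzoyl-4-(4-chloro-2-methylbutan-2-yl)-7-hydroxy-5-methoxy-3,4-dihydro-2H-chromen-2-one | O=C1C[C@H](C(C)(C)CCCl)c2c(OC)cc(O)c(C(=O)c3ccccc3)c2O1 | intermediate
10 | dimethylsulfoxonium (4R)-4-(3-benzoyl-2,4-dihydroxy-6-methoxyphenyl)-7-chloro-5,5-dimethyl-2-oxoheptylide | CS(C)(=O)=CC(=O)C[C@H](C(C)(C)CCCl)c1c(OC)cc(O)c(C(=O)c2ccccc2)c1O | intermediate
11 | (5R)-9-benzoyl-5-(4-chloro-2-methylbutan-2-yl)-8-hydroxy-6-methoxy-4,5-dihydro-1-benzoxepin-3(2H)-one | O=C1COc2c(C(=O)c3ccccc3)c(O)cc(OC)c2[C@@H](C(C)(C)CCCl)C1 | intermediate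
12 | (5R)-9-benzoyl-5-(4-chloro-2-methylbutan-2-yl)-8-hydroxy-6-methoxy-3-(propan-2-ylidene)-2,3,4,5-tetrahydro-1-benzoxepine | CC(C)=C1COc2c(C(=O)c3ccccc3)c(O)cc(OC)c2[C@@H](C(C)(C)CCCl)C1 | intermediate
13 | spirodienone (C3 S, C5' R): 2,5-cyclohexadien-1-one (C9=O) with benzoyl on C1 and methoxy on C4, C3 spiro-fused to the 2,2-dimethylcyclopentane, oxepine bridge O2–C6H2–C7(=CMe2)–C4'H2–C5' retained | CC(C)=C1COC2=C(C(=O)c3ccccc3)C(=O)C=C(OC)[C@@]24CCC(C)(C)[C@H]4C1 | intermediate
14 | Claisen ketone (C1 R, C3 S, C5' R): C1 quaternary with benzoyl and C8Me2, C2 and C9 ketones, C4 methoxy enol ether, exocyclic methylene C7=C6H2 in the carbocyclic seven-membered ring C1–C2–C3–C5'–C4'–C7–C8 | C=C1C[C@@H]2C(C)(C)CC[C@@]23C(OC)=CC(=O)[C@](C(=O)c4ccccc4)(C3=O)C1(C)C | intermediate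
15 | demethylated enol of 14 (C4–OH vinylogous acid; lithium enolate in the flask) | C=C1C[C@@H]2C(C)(C)CC[C@@]23C(O)=CC(=O)[C@](C(=O)c4ccccc4)(C3=O)C1(C)C | intermediate
16 | Cope product (C3 S, C5 S, C5' R): C5–H bridged to C7 through C6H2, exocyclic C7=C8Me2, C4 ketone, benzoyl triketone enol at C1/C9 | CC(C)=C1C[C@@H]2C(C)(C)CC[C@]23C(=O)C(C(=O)c4ccccc4)=C(O)[C@H](C1)C3=O | intermediate
17 | geranyl bromide, (2E)-1-bromo-3,7-dimethylocta-2,6-diene | CC(C)=CCC/C(C)=C/CBr | starting material
18 | C5-geranylated 16 (C3 S, C5 S, C5' R) | CC(C)=CCC/C(C)=C/C[C@@]12CC(=C(C)C)C[C@@H]3C(C)(C)CC[C@]3(C1=O)C(=O)C(C(=O)c1ccccc1)=C2O | intermediate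
19 | (1R,3S,7R,9R,11S)-11-benzoyl-1-[(2E)-3,7-dimethylocta-2,6-dien-1-yl]-6,6,10,10-tetramethyltetracyclo[7.3.1.1(3,11).0(3,7)]tetradecane-2,12,14-trione (CNP0168637.1) | CC(C)=CCC/C(C)=C/C[C@@]12C[C@H]3C[C@@H]4C(C)(C)CC[C@]4(C1=O)C(=O)[C@@](C(=O)c1ccccc1)(C2=O)C3(C)C | target

Total step count: 13. Longest linear sequence: 13 steps (1 → 19).

**Steps most likely to fail**

Step 6. The risk is slow hydride transfer to the congested β-carbon (flanked by the tert-alkyl group and the peri methoxy group), with eroded facial discrimination and possibly competing reduction of the aryl ketone. The fallback replaces asymmetric catalysis by resolution. It sets out from 8: conjugate reduction with achiral Stryker reagent gives the racemic dihydrocoumarin F1; aminolysis with (S)-1-phenylethylamine gives two diastereomeric hydroxy-amides, from which the (3R)-amide F2 is separated by crystallisation or chromatography; acid-catalysed relactonisation (p-TsOH, toluene, reflux) expels the amine and comes back to the route at 9.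

Step 11. The risk is that, after the Claisen stage, the allyl unit does not migrate from C1 to C5 (a strained chair in the tethered array) or is lost by deallylation. The fallback forms C5–C6 by SN2 instead of a sigmatropic shift and also makes step 13 unnecessary. It sets out from 14, isolated by stopping after the thermal Claisen stage. Radical hydrothiolation (PhSH, AIBN) adds sulfur to C6 and hydrogen to C7 from the exo face to give the sulfide F3. LiCl/DMSO demethylation gives the enol F4. C-geranylation at C5 with 17 and K2CO3 gives the geranylated enol F5. S-Methylation with MeOTf gives the sulfonium salt F6, and DBU closes C5–C6 by intramolecular C-alkylation with loss of thioanisole, coming back to the route at 19.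

Step 13. The risk is protonation of the geranyl alkenes, with capture of the resulting cations by enol oxygen, in competition with the desired closure. The fallback reverses the order so that no acid meets the geranyl chain. It sets out from 16: the same acid-mediated closure gives the geranyl-free cage F7. Bridgehead deprotonation at C5, the only acidic C–H left, with LiTMP and alkylation with 17 (bridgehead enolate alkylation as practised on bicyclo[3.3.1]nonane-triones) comes back to the route at 19.

**Further compounds**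

F1 | step 6 | racemic 8-benzoyl-4-(4-chloro-2-methylbutan-2-yl)-7-hydroxy-5-methoxy-3,4-dihydro-2H-chromen-2-one | O=C1CC(C(C)(C)CCCl)c2c(OC)cc(O)c(C(=O)c3ccccc3)c2O1
F2 | step 6 | (3R)-3-(3-benzoyl-2,4-dihydroxy-6-methoxyphenyl)-6-chloro-4,4-dimethyl-N-[(1S)-1-phenylethyl]hexanamide | C[C@H](NC(=O)C[C@H](C(C)(C)CCCl)c1c(OC)cc(O)c(C(=O)c2ccccc2)c1O)c1ccccc1
F3 | step 11 | phenylthio adduct of 14 (PhS on C6, H on C7 exo) | c1ccccc1SC[C@H]1C[C@@H]2C(C)(C)CC[C@@]23C(OC)=CC(=O)[C@](C(=O)c4ccccc4)(C3=O)C1(C)C
F4 | step 11 | demethylated enol of F3 | c1ccccc1SC[C@H]1C[C@@H]2C(C)(C)CC[C@@]23C(O)=CC(=O)[C@](C(=O)c4ccccc4)(C3=O)C1(C)C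
F5 | step 11 | C5-geranylated enol of F4 | c1ccccc1SC[C@H]1C[C@@H]2C(C)(C)CC[C@@]23C(O)=C(C/C=C(\C)CCC=C(C)C)C(=O)[C@](C(=O)c4ccccc4)(C3=O)C1(C)C
F6 | step 11 | S-methyl sulfonium triflate of F5 | C[S+](c1ccccc1)C[C@H]1C[C@@H]2C(C)(C)CC[C@@]23C(O)=C(C/C=C(\C)CCC=C(C)C)C(=O)[C@](C(=O)c4ccccc4)(C3=O)C1(C)C.[O-]S(=O)(=O)C(F)(F)F
F7 | step 13 | geranyl-free cage (C5–H analogue of 19) | [C@@H]12C[C@H]3C[C@@H]4C(C)(C)CC[C@]4(C1=O)C(=O)[C@@](C(=O)c1ccccc1)(C2=O)C3(C)C
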